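(The earlier runs and the new flask were generated by integration with made-up constants.)

Start from the delta run: after the feed stops at 15 h, substrate falls from 39.4 % to 18.2 % by 20.0 h, with partner charged at 3 M against 0.50 M of substrate. Take logarithms, then divide that slope by a [partner] of about 2.50 M. This reading gives the substrate clock 0.0618 M⁻¹ h⁻¹: the pseudo-first-order decay constant of substrate, every loss of substrate counted, per unit of [partner].

| flask | substrate | partner | remark | time |
|---|---|---|---|---|
| alpha | 0.50 M (fed, over 15 h) | 0.75 M | run made earlier |  |
| delta | 0.50 M (fed, over 15 h) | 3 M | run made earlier |  |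
| epsilon | 1 M (fed, over 15 h) | 1.5 M | run made earlier |  |
| flask | 0.50 M (fed, over 15 h) | 1.50 M |  | 30 h |

| run | time / h | substrate / % | side product B / % | over-reaction product / % | target / % |
|---|---|---|---|---|---|
| alpha | 2.50 | 16.3 | 0.2 | 0 | 1.1 |
| alpha | 6.00 | 35.7 | 0.1 | 0.1 | 5.0 |
| alpha | 12.0 | 63.2 | 0.7 | 1.0 | 14.3 |
| alpha | 20.0 | 63.1 | 6.5 | 1.6 | 29.1 |
| delta | 5.00 | 23.6 | 0.6 | 0.6 | 9.3 |
| delta | 10.0 | 32.7 | 0.9 | 4.2 | 27.7 |
| delta | 15.0 | 39.4 | 4.3 | 11.4 | 46.1 |
| delta | 20.0 | 18.2 | 6.4 | 21.3 | 53.2 |
| epsilon | 2.50 | 15.1 | 0.3 | 0.5 | 0.7 |
| epsilon | 6.00 | 31.9 | 0 | 0.7 | 8.1 |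
| epsilon | 12.0 | 52.1 | 2.0 | 2.1 | 22.5 |
| epsilon | 20.0 | 43.4 | 13.7 | 6.2 | 37.7 |

(readings scatter by 0.5 percentage points)

- percentages count the substrate that a species holds: one side product B counts as two
- steps that have been proposed: substrate + partner -> target; 2 partner -> side product A; substrate + target -> side product B; partner + target -> over-reaction product
- percentages count the whole charge, also what has not yet gone in

* the largest share of what was charged as substrate, at 30 h belongs to (target / side product B / over-reaction product / substrate)
* the largest share itself, whichever of these holds it, in percent of the substrate charged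

In the flask, set [partner] at 1.25 M, the charge less half the substrate charge, so reckon the decay of substrate at 0.0772 h⁻¹. Solve two extremes. With the charge all in at the start, 9.86 % stands at 30 h; with it all in at the end of the feed, 31.4 %. Each portion enters between those moments, so the real flask lies between; place it midway on the log scale, at 17.6 %.

Now read the target share of what has left substrate at 20.0 h: 65.0 % in delta, 66.6 % in epsilon. The flask's partner-to-substrate ratio of 3.00 lies between theirs. Delta's substrate at that reading, 18.2 %, stands near the midway 17.6 %, so carry delta's share over and reckon target in the flask at 53.6 %. That leaves 28.8 % for side product B and over-reaction product together, less than target. Even at the later extreme, target at 44.6 % stands above substrate.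

The forecast, slightly lower than this reckoning, gives target at 52 %: “Target clearly holds the most”.

The flask gives target at 50.6 %, with substrate at 20.2 %.

    substrate + partner → target (k = 9.10 × 10⁻⁴ M⁻¹ min⁻¹)
    2 partner → side product A (k = 5.50 × 10⁻⁶ M⁻¹ min⁻¹)
    substrate + target → side product B (k = 7.00 × 10⁻⁴ M⁻¹ min⁻¹)
    partner + target → over-reaction product (k = 2.50 × 10⁻⁴ M⁻¹ min⁻¹)

In the flask at 30.0 h, substrate + partner runs 5.3 times as fast as substrate + target, down from 11 at 14.3 h. At that moment it runs 1.5 times as fast as partner + target, so the two losses of target together come to 0.876 of target formation. Take the clock to the neighbour flask with 0.38 M of partner, whose [partner] averaged between charge and 30.0 h is 0.302 M: the midway reckoning gives 65.7 % of substrate, and that neighbour flask holds 65.6 %.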